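The data were computed for substances that don't exist, and the scatter is random.

A small charge of substrate at a fixed loading of 0.02 mol% also brings a small amount of enzyme, so I ask how the percent of target at 3.0 min moves with the charge, since birch and oak differ in nothing else.

in all of them: enzyme 0.02 mol%

| run | substrate | remark | time |
|---|---|---|---|
| amber | 0.061 M | run made earlier |  |
| grey | 0.082 M | run made earlier |  |
| red | 0.091 M | run made earlier |  |
| birch | 0.10 M |  | 3.0 min |
| oak | 0.060 M |  | 3.0 min |

- amber (time / min: target / %, substrate / %): 0.667: 5.2, 92.4; 1.33: 9.9, 89.7; 2.00: 14.3, 85.2; 2.50: 16.6, 82.2; 3.00: 18.2, 80.0
- grey (time / min: target / %, substrate / %): 0.250: 3.7, 97.0; 0.417: 5.0, 94.0; 0.833: 8.4, 94.0; 1.50: 13.3, 89.3; 3.00: 21.3, 79.1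
- red (time / min: target / %, substrate / %): 0.667: 6.2, 93.2; 1.33: 11.7, 87.0; 2.00: 18.0, 82.0; 2.50: 19.7, 78.0; 3.00: 22.7, 75.8

(each reading ± 1 percentage point)

- the earlier runs were read with a standard deviation of 1 percentage point
- a reading or a percentage of target counts all its forms, free or not
- where the amount of substrate changes, what is given in equivalents or mol% on it follows

1. which one finishes higher in amount of target, in percent of the substrate charged ("neither" within 2 percentage points) (birch / oak / neither)
2. amount of target at the end, in percent of the substrate charged, birch
3. amount of target at the end, in percent of the substrate charged, oak

My first guess is that the yield goes roughly with the charge, as for a step first order in both enzyme and substrate, which from amber's 18.2% puts red at 27.2%; but red reads 22.7%, far outside a scatter of 1 percentage point, so that guess falls. The opposite guess, a step zero order in substrate with a yield indifferent to the charge, falls too, since amber and red stand 4.5 points apart. Between the two, amber and red read as an order of 0.552 on the charge, so I freeze the order at 0.5 and multiply each run's target at 3.0 min by the square root of birch's charge over that run's own charge. Amber, grey and red then give 23.3%, 23.5% and 23.8%, and their mean, 23.5%, is the referred yield, the number I carry.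

Amber's curve bends, its last interval gaining less per minute than its first, so no rate can be frozen; yet I freeze nothing in time, for the readings and the questions stand at the same 3.0 min. Birch lies beyond red's charge, but the referred yield drifts by 0.50 points across the three runs, inside the scatter. So I commit to 23.5% for birch and 18.2% for oak, a gap of 5.3 points against a margin of 2 points.

The forecast says birch, with 24% for birch and 18% for oak, because the yield “scales roughly as concentration to the power 0.5”; my birch lies a little below its figure.

The flask gives birch, with 24.9% for birch and 20.3% for oak.

    substrate + enzyme → target + enzyme, rate k1*[substrate]*[enzyme]/(1 + ([substrate]/Km1)) (0.180 M, k = 160 L mol⁻¹ s⁻¹)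
    enzyme + target ⇌ idle complex, settled at all times (K = 28.0 L mol⁻¹)
    crystals ⇌ target, rate k3*(cs3 - [target]) while solid is left; crystals form when [target] > cs3 (solubility = 38.0 mM, k = 0.0380 s⁻¹)

Birch stands 1.4 points above the referred yield, and oak, referred the same way, comes to 26.2%. The main reason for the gap is the difference in concentration of substrate: with that difference taken away, so that oak is charged at birch's concentration, oak goes from 20.3% to 24.9%. Carried to the neighbour charged with 0.40 M, the referred yield gives 47.1%, whereas that flask reaches 31.1%, idle complex and crystals counted in, with 59.7% of its catalyst held as idle complex, the off-cycle form.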